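**Retrosynthetic overview**

1. Kazinol K 19 ⇐ global deprotection with NaSEt ⇐ 18 ⇐ B-alkyl Suzuki–Miyaura coupling joining the C6 side chain of the ring B chromene 11 (6-allyl) to the ring A bromide 16 (from resorcinol; an aromatic Claisen rearrangement sets the 1,1-dimethylallyl group).
2. 11 ⇐ quinone monoketal 8 + prenyl metal in one operation: 1,2-addition to C5=O, then acid closes the pyran ring through the O1–C8a bond and re-aromatizes ring B.
3. Feature used: in ring B, C5 (prenyl) is para to C8 (OH), and C8a lies between C8 and C4a, the carbon holding the C4=C3–C2(CH3)2–O1 chain. Drawn as a cyclohexa-2,5-diene with a carbinol at C5 and a dimethyl ketal at C8, C8a is an allylic terminus within reach of O1; loss of water (C5) and methanol (C8) restores the benzene ring.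
4. 8 ⇐ cis-diol phenol 7 (PhI(OAc)2, MeOH) ⇐ 8-allyl-6-methoxycoumarin 5 (MeLi) ⇐ 2-hydroxy-5-methoxybenzaldehyde 1; the lactone fixes the Z alkene, and its ring oxygen (on C5) is the one later expelled as water.
5. Ring order: benzene rings A and B are bought; a temporary lactone ring is made (step 2) and opened (step 3); ring B is dearomatized (step 4); the pyran ring is closed and ring B re-aromatized in step 5.

Key step: step 5

Remark on the chemistry: the target has no stereocentre; the only stereochemical element to carry is the cis C3=C4 alkene, which is taken from a lactone ring. Locants O1, C2, C3, C4, C4a, C5, C6, C7, C8, C8a are those of the 2H-chromene of ring B in the target and denote the same atoms in every intermediate; ring A is the resorcinol ring; prenyl = 3-methylbut-2-en-1-yl.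

Step 1
Reactants: 1 2-hydroxy-5-methoxybenzaldehyde
Product: 2 5-methoxy-2-(prop-2-en-1-yloxy)benzaldehyde
Conditions: allyl bromide, K2CO3, DMF, 25 °C
Reagents that add atoms: allyl bromide, C=CCBr
Why: Williamson ether synthesis of a phenoxide with a primary allylic bromide should go cleanly; no stereocentre is formed.

Step 2
Reactants: 2 5-methoxy-2-(prop-2-en-1-yloxy)benzaldehyde
Product: 5 6-methoxy-8-(prop-2-en-1-yl)-2H-chromen-2-one, via aryl allyl ether acrylate 3 (not isolated), via ortho-allylphenol acrylate 4 (not isolated)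
Conditions: Ph3P=CHCO2Et, N,N-diethylaniline, 215 °C
Reagents that add atoms: ethyl (triphenylphosphoranylidene)acetate, CCOC(=O)C=P(c1ccccc1)(c1ccccc1)c1ccccc1
Why: Wittig olefination, aromatic Claisen rearrangement to the only free ortho position, and thermal E/Z isomerization with lactonization should follow one another in the hot amine (the known one-pot route to 8-allylcoumarins); the lactone ring fixes the cis C3=C4 alkene.

Step 3
Reactants: 5 6-methoxy-8-(prop-2-en-1-yl)-2H-chromen-2-one
Product: 7 2-[(1Z)-3-hydroxy-3-methylbut-1-en-1-yl]-4-methoxy-6-(prop-2-en-1-yl)phenol, via cis-enone lithium phenolate 6 (not isolated)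
Conditions: MeLi (excess), THF, −78 to 0 °C; aq. NH4Cl, 0 °C; crude product used at once
Reagents that add atoms: methyllithium, [Li]C
Why: Double 1,2-addition of an organolithium to the coumarin carbonyl (lactone opening, then ketone addition) is the classical entry to cis-2-(3-hydroxy-3-methylbut-1-enyl)phenols, and the Z alkene is inherited unchanged from the ring.

Step 4
Reactants: 7 2-[(1Z)-3-hydroxy-3-methylbut-1-en-1-yl]-4-methoxy-6-(prop-2-en-1-yl)phenol
Product: 8 2-[(1Z)-3-hydroxy-3-methylbut-1-en-1-yl]-4,4-dimethoxy-6-(prop-2-en-1-yl)cyclohexa-2,5-dien-1-one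
Conditions: PhI(OAc)2, NaHCO3, MeOH, 0 °C
Reagents that add atoms: methanol, CO
Why: Oxidative dearomatization of a 4-methoxyphenol with a trivalent iodine reagent in methanol should give the quinone monoketal, methanol adding at the para carbon C8 that already bears OMe; no stereocentre is formed.

Step 5
Reactants: 8 2-[(1Z)-3-hydroxy-3-methylbut-1-en-1-yl]-4,4-dimethoxy-6-(prop-2-en-1-yl)cyclohexa-2,5-dien-1-one
Product: 11 8-methoxy-2,2-dimethyl-5-(3-methylbut-2-en-1-yl)-6-(prop-2-en-1-yl)-2H-chromene, via quinol ketal 9 (not isolated), via dihydrochromene ketal 10 (not isolated)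
Conditions: prenylbarium chloride (2.3 equiv; from prenyl chloride and activated zerovalent barium, itself from BaI2 and lithium biphenylide), THF, −78 °C, inverse addition; then camphorsulfonic acid (slight excess over the alkoxides), 4 Å MS, CH2Cl2, −78 to 0 °C
Reagents that add atoms: prenylbarium chloride, CC(C)=CC[Ba]Cl (made in the flask from prenyl chloride, CC(C)=CCCl)
Why: Proposed new method: the α-selective allylic barium reagent should add 1,2 to the only carbonyl (C5) to give quinol ketal 9, and on acidification the tertiary, doubly allylic C5–OH should ionize to a pentadienyl cation with termini C8a and C7; the side-chain hydroxyl, held over C8a by the Z alkene, captures C8a in a 6-endo-trig SN2′-type closure that forms the O1–C8a bond of the pyran ring (10), and loss of methanol from the C8 ketal then re-aromatizes ring B. The closest known reaction types are the α-selective allylbarium addition to ketones, the acid-induced dienol–benzene aromatization of quinol ketals, and the acid-promoted SN2′ substitution of quinone monoacetals by nucleophiles with loss of methanol; what is new is a tethered oxygen nucleophile attacking the carbon next to the ketal. No stereocentre has to be controlled: C5 of 9 and C8a of 10 are racemic and both become sp2. The step needs α- and not γ-attack of the prenyl metal (secured by barium at −78 °C), ionization at C5 rather than hydrolysis or 1,2-shift chemistry at the ketal (secured by excluding water with molecular sieves, so that ketal ionization is only a reversible resting state), and capture at C8a rather than at C7 or by a methoxy shift (secured by the six-membered reach of O1 and by the irreversible aromatization).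

Step 6
Reactants: 12 resorcinol
Product: 13 3-[(3-methylbut-2-en-1-yl)oxy]phenol
Conditions: prenyl bromide (0.5 equiv), K2CO3, acetone, 56 °C; excess resorcinol recovered
Reagents that add atoms: prenyl bromide, CC(C)=CCBr
Why: Williamson mono-O-alkylation; the excess of the diol should hold back the bis-ether.

Step 7
Reactants: 13 3-[(3-methylbut-2-en-1-yl)oxy]phenol
Product: 14 4-(2-methylbut-3-en-2-yl)benzene-1,3-diol
Conditions: N,N-diethylaniline, 190 °C
Reagents that add atoms: none
Why: Aromatic Claisen rearrangement of the aryl prenyl ether should transfer the allyl unit with inversion, giving the 1,1-dimethylallyl group ortho to oxygen at C6 (para to the free OH) rather than at the crowded C2 between the oxygens; the basic amine solvent suppresses acid-induced ring closure.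

Step 8
Reactants: 14 4-(2-methylbut-3-en-2-yl)benzene-1,3-diol
Product: 15 4-bromo-6-(2-methylbut-3-en-2-yl)benzene-1,3-diol
Conditions: NBS (1.0 equiv), MeCN, −30 °C
Reagents that add atoms: N-bromosuccinimide, O=C1CCC(=O)N1Br
Why: Electrophilic aromatic bromination at the free position ortho to one hydroxyl and para to the other (the site of the later propyl chain) should outrun any reaction of the hindered monosubstituted alkene.

Step 9
Reactants: 15 4-bromo-6-(2-methylbut-3-en-2-yl)benzene-1,3-diol
Product: 16 4-bromo-6-(2-methylbut-3-en-2-yl)-1,3-phenylene bis(2,2-dimethylpropanoate)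
Conditions: PivCl, Et3N, DMAP (cat.), CH2Cl2, 0 to 25 °C
Reagents that add atoms: pivaloyl chloride, CC(C)(C)C(Cl)=O
Why: Acylation of both phenols under DMAP catalysis should give pivalates that survive the coupling, make the aryl bromide a better partner for oxidative addition, and fall off under the thiolate conditions of the last step.

Step 10
Reactants: 11 8-methoxy-2,2-dimethyl-5-(3-methylbut-2-en-1-yl)-6-(prop-2-en-1-yl)-2H-chromene; 16 4-bromo-6-(2-methylbut-3-en-2-yl)-1,3-phenylene bis(2,2-dimethylpropanoate)
Product: 18 4-{3-[8-methoxy-2,2-dimethyl-5-(3-methylbut-2-en-1-yl)-2H-chromen-6-yl]propyl}-6-(2-methylbut-3-en-2-yl)-1,3-phenylene bis(2,2-dimethylpropanoate), via B-alkyl-9-BBN 17 (not isolated)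
Conditions: 9-BBN (1.05 equiv), THF, 0 to 25 °C; then 16, Pd(dppf)Cl2 (5 mol%), K3PO4, H2O (few equiv), DMF, 50 °C
Reagents that add atoms: none
Why: Anti-Markovnikov hydroboration with 9-BBN should take only the monosubstituted allyl alkene of 11 (the prenyl alkene is trisubstituted and the chromene alkene is hindered), and the B-alkyl Suzuki–Miyaura coupling then joins the sp3 carbon to ring A.

Step 11
Reactants: 18 4-{3-[8-methoxy-2,2-dimethyl-5-(3-methylbut-2-en-1-yl)-2H-chromen-6-yl]propyl}-6-(2-methylbut-3-en-2-yl)-1,3-phenylene bis(2,2-dimethylpropanoate)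
Product: 19 Kazinol K
Conditions: NaSEt (excess), DMF, 110 °C; aq. HCl work-up to pH 5 under N2
Reagents that add atoms: none
Why: The thiolate should cleave the two aryl pivalates by acyl transfer and the aryl methyl ether by SN2 attack at methyl (nucleophilic demethylation), conditions to which the alkenes and the chromene are inert.

**Compound list**

1 | 2-hydroxy-5-methoxybenzaldehyde | O=Cc1cc(OC)ccc1O | starting material
2 | 5-methoxy-2-(prop-2-en-1-yloxy)benzaldehyde | C=CCOc1ccc(OC)cc1C=O | intermediate
3 | ethyl (2E)-3-[5-methoxy-2-(prop-2-en-1-yloxy)phenyl]prop-2-enoate | C=CCOc1ccc(OC)cc1/C=C/C(=O)OCC | intermediate (not isolated)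
4 | ethyl (2E)-3-[2-hydroxy-5-methoxy-3-(prop-2-en-1-yl)phenyl]prop-2-enoate | C=CCc1cc(OC)cc(/C=C/C(=O)OCC)c1O | intermediate (not isolated)
5 | 6-methoxy-8-(prop-2-en-1-yl)-2H-chromen-2-one | C=CCc1cc(OC)cc2C=CC(=O)Oc12 | intermediate
6 | lithium 4-methoxy-2-[(1Z)-3-oxobut-1-en-1-yl]-6-(prop-2-en-1-yl)phenolate | C=CCc1cc(OC)cc(/C=C\C(C)=O)c1[O-].[Li+] | intermediate (not isolated)
7 | 2-[(1Z)-3-hydroxy-3-methylbut-1-en-1-yl]-4-methoxy-6-(prop-2-en-1-yl)phenol | C=CCc1cc(OC)cc(/C=C\C(C)(C)O)c1O | intermediate
8 | 2-[(1Z)-3-hydroxy-3-methylbut-1-en-1-yl]-4,4-dimethoxy-6-(prop-2-en-1-yl)cyclohexa-2,5-dien-1-one | C=CCC1=CC(OC)(OC)C=C(/C=C\C(C)(C)O)C1=O | intermediate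
9 | 2-[(1Z)-3-hydroxy-3-methylbut-1-en-1-yl]-4,4-dimethoxy-1-(3-methylbut-2-en-1-yl)-6-(prop-2-en-1-yl)cyclohexa-2,5-dien-1-ol (racemic) | C=CCC1=CC(OC)(OC)C=C(/C=C\C(C)(C)O)C1(O)CC=C(C)C | intermediate (not isolated)
10 | 8,8-dimethoxy-2,2-dimethyl-5-(3-methylbut-2-en-1-yl)-6-(prop-2-en-1-yl)-8,8a-dihydro-2H-chromene (racemic) | C=CCC1=CC(OC)(OC)C2OC(C)(C)C=CC2=C1CC=C(C)C | intermediate (not isolated)
11 | 8-methoxy-2,2-dimethyl-5-(3-methylbut-2-en-1-yl)-6-(prop-2-en-1-yl)-2H-chromene | C=CCc1cc(OC)c2OC(C)(C)C=Cc2c1CC=C(C)C | intermediate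
12 | resorcinol (benzene-1,3-diol) | Oc1cccc(O)c1 | starting material
13 | 3-[(3-methylbut-2-en-1-yl)oxy]phenol | CC(C)=CCOc1cccc(O)c1 | intermediate
14 | 4-(2-methylbut-3-en-2-yl)benzene-1,3-diol | C=CC(C)(C)c1ccc(O)cc1O | intermediate
15 | 4-bromo-6-(2-methylbut-3-en-2-yl)benzene-1,3-diol | C=CC(C)(C)c1cc(Br)c(O)cc1O | intermediate
16 | 4-bromo-6-(2-methylbut-3-en-2-yl)-1,3-phenylene bis(2,2-dimethylpropanoate) | C=CC(C)(C)c1cc(Br)c(OC(=O)C(C)(C)C)cc1OC(=O)C(C)(C)C | intermediate
17 | 9-{3-[8-methoxy-2,2-dimethyl-5-(3-methylbut-2-en-1-yl)-2H-chromen-6-yl]propyl}-9-borabicyclo[3.3.1]nonane | CC(C)=CCc1c(CCCB2C3CCCC2CCC3)cc(OC)c2OC(C)(C)C=Cc12 | intermediate (not isolated)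
18 | 4-{3-[8-methoxy-2,2-dimethyl-5-(3-methylbut-2-en-1-yl)-2H-chromen-6-yl]propyl}-6-(2-methylbut-3-en-2-yl)-1,3-phenylene bis(2,2-dimethylpropanoate) | C=CC(C)(C)c1cc(CCCc2cc(OC)c3OC(C)(C)C=Cc3c2CC=C(C)C)c(OC(=O)C(C)(C)C)cc1OC(=O)C(C)(C)C | intermediate
19 | Kazinol K, 4-{3-[8-hydroxy-2,2-dimethyl-5-(3-methylbut-2-en-1-yl)-2H-chromen-6-yl]propyl}-6-(2-methylbut-3-en-2-yl)benzene-1,3-diol | C=CC(C)(C)c1cc(CCCc2cc(O)c3OC(C)(C)C=Cc3c2CC=C(C)C)c(O)cc1O | target

**Step count and risks**

Total step count: 11. Longest linear sequence: 7 steps (steps 1 to 5, then 10 and 11).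

Steps most likely to fail:

1. Step 5 (bears the label). What may go wrong: attack of the allylic metal through its γ-terminus, which would place a 1,1-dimethylallyl group on C5; hydrolysis of the ketal, or a 1,2-shift of the prenyl or a methoxy group, outrunning the ring closure; premature ionization of the side-chain tertiary alcohol. Fallback (sets out from 8, returns at 11): the tertiary alcohol of 8 is added to C8a, the β-carbon of the dienone, in an intramolecular oxa-Michael reaction (DBU or catalytic KOtBu, THF, 0 °C). Mild acid (PPTS, CH2Cl2) then eliminates methanol from the adduct, the known conjugate addition and aromatization chemistry of quinone monoketals, which should give the phenol 6-allyl-8-methoxy-2,2-dimethyl-2H-chromen-5-ol F1 with the same O1–C8a ring closure. F1 is converted with Tf2O and pyridine into 6-allyl-8-methoxy-2,2-dimethyl-2H-chromen-5-yl trifluoromethanesulfonate F2. A linear-selective Negishi coupling of F2 with prenylzinc bromide (Pd(OAc)2 with a CPhos-type biarylphosphine, THF) should then put the prenyl group on C5 and give 11.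

2. Step 3. What may go wrong: loss of the cis-diol through acid- or heat-induced ring closure by the phenolic oxygen (dehydration to the isomeric 2,2-dimethylchromene) during work-up or storage; conjugate addition of the organolithium; enolization of the intermediate methyl ketone. Fallback (sets out from 5, returns at 8): after the MeLi addition the dilithium salt is silylated in the same flask with Me3SiCl to give {2-allyl-4-methoxy-6-[(1Z)-3-methyl-3-(trimethylsilyloxy)but-1-en-1-yl]phenoxy}trimethylsilane F3, so that the free ortho-hydroxy cis-allylic alcohol is never handled. F3 is then treated with K2CO3 in MeOH at 0 °C, which unmasks the phenol, followed by PhI(OAc)2; the tertiary silyl ether is lost in the same basic methanol and the quinone monoketal 8 should result.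

3. Step 7. What may go wrong: poor regiocontrol of the sigmatropic shift (migration to C2 between the two oxygens), an abnormal Claisen pathway, or ring closure of the ortho-(1,1-dimethylallyl)phenol onto its alkene at 190 °C. Fallback (sets out from 12, returns at 14): resorcinol is monobrominated with NBS to 4-bromobenzene-1,3-diol F4 and protected with MOMCl and iPr2NEt as 1-bromo-2,4-bis(methoxymethoxy)benzene F5. A ligand-controlled, branched-selective Suzuki–Miyaura coupling of F5 with prenylboronic acid pinacol ester (Pd(OAc)2, biarylphosphine, K3PO4) should give 2,4-bis(methoxymethoxy)-1-(2-methylbut-3-en-2-yl)benzene F6 with the carbon–carbon bond at the tertiary end of the allyl unit. Mild acid (HCl, MeOH, 25 °C) then frees the diol 14.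

**Further compounds**

F1 | step 5 | 6-allyl-8-methoxy-2,2-dimethyl-2H-chromen-5-ol | C=CCc1cc(OC)c2OC(C)(C)C=Cc2c1O
F2 | step 5 | 6-allyl-8-methoxy-2,2-dimethyl-2H-chromen-5-yl trifluoromethanesulfonate | C=CCc1cc(OC)c2OC(C)(C)C=Cc2c1OS(=O)(=O)C(F)(F)F
F3 | step 3 | {2-allyl-4-methoxy-6-[(1Z)-3-methyl-3-(trimethylsilyloxy)but-1-en-1-yl]phenoxy}trimethylsilane | C=CCc1cc(OC)cc(/C=C\C(C)(C)O[Si](C)(C)C)c1O[Si](C)(C)C
F4 | step 7 | 4-bromobenzene-1,3-diol | Oc1ccc(Br)c(O)c1
F5 | step 7 | 1-bromo-2,4-bis(methoxymethoxy)benzene | COCOc1ccc(Br)c(OCOC)c1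
F6 | step 7 | 2,4-bis(methoxymethoxy)-1-(2-methylbut-3-en-2-yl)benzene | C=CC(C)(C)c1ccc(OCOC)cc1OCOC
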